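**Plan**

1. Numbering for all ring compounds: O1, C2 (guaiacyl), C3 (CH3), C4 (syringylmethyl, benzylic carbon C7'), C5 (CH2). The target is (2R,3R,4R), that is 2,3-trans and 3,4-trans.
2. Cuts: O1–C5 first (1,4-diol, hence the C5 lactone). Then C4–C7' and C3–CH3 together, back to an (R)-2-aryl butenolide and a protected syringyl bromide. Last, the butenolide C3=C4 bond (metathesis) and the C2–vinyl bond.
3. Enabling feature: with C5 as a carbonyl, C3 and C4 are the β- and α-carbons of an enoate locked in a flat five-membered ring. The C2, C3 and C4 substituents sit on alternating faces, so each new group can enter opposite to its neighbour.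
4. Forward order: the lactone ring arises by ring-closing metathesis, and the methyl and arylmethyl groups are added to it in one flask. The lactone is then reduced open, the tetrahydrofuran ring is closed by O1 attacking C5, and debenzylation ends the route.
5. Stereochemistry: C2 comes from a lipase kinetic resolution, and C3 and C4 follow by relay from C2. The C2–O1 bond is never broken once it is set.

Key step: step 8

Assumption: the lipase shows its usual size preference for secondary alcohols (aryl as the large group, vinyl as the medium group), so the (R)-alcohol is the enantiomer that is acylated. Systematic names keep their own locants; the discussion uses the target numbering given above.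

**Step 1**
Reactants: 1 vanillin
Product: 2 4-(benzyloxy)-3-methoxybenzaldehyde
Conditions: BnBr, K2CO3, DMF, 60 °C
Reagents that add atoms: benzyl bromide, BrCc1ccccc1
Why: Williamson ether synthesis on the acidic phenol; the benzyl ether tolerates Grignard, cuprate, enolate and hydride reagents and is removed at the end under neutral conditions.

**Step 2**
Reactants: 2 4-(benzyloxy)-3-methoxybenzaldehyde; 3 vinylmagnesium bromide
Product: 4 (±)-1-[4-(benzyloxy)-3-methoxyphenyl]prop-2-en-1-ol
Conditions: THF, −20 → 0 °C; then sat. aq. NH4Cl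
Reagents that add atoms: none
Why: Grignard 1,2-addition to a non-enolisable aromatic aldehyde forms the carbinol centre (future C2) as the racemate, and the buffered quench avoids ionisation of the electron-rich benzylic allylic alcohol.

**Step 3**
Reactants: 4 (±)-1-[4-(benzyloxy)-3-methoxyphenyl]prop-2-en-1-ol; 5 vinyl (E)-but-2-enoate (vinyl crotonate)
Product: 6 (1R)-1-[4-(benzyloxy)-3-methoxyphenyl]prop-2-en-1-yl (E)-but-2-enoate
Conditions: 5 (3 equiv), Novozym 435 (immobilised lipase B of Candida antarctica), MTBE, 35 °C, stopped short of half conversion; chromatography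
Reagents that add atoms: none
Why: Lipase-catalysed kinetic resolution by irreversible transesterification with an enol ester should acylate only the (R)-alcohol, which fixes C2 and also installs the enoate needed for ring closure without any acid chloride or amine base.

**Step 4**
Reactants: 6 (1R)-1-[4-(benzyloxy)-3-methoxyphenyl]prop-2-en-1-yl (E)-but-2-enoate
Product: 7 (5R)-5-[4-(benzyloxy)-3-methoxyphenyl]furan-2(5H)-one
Conditions: second-generation Grubbs catalyst (H2IMes)(PCy3)Cl2Ru=CHPh (5 mol %), CH2Cl2 (0.01 M), reflux, argon sparge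
Reagents that add atoms: none
Why: In this ring-closing metathesis of an allyl enoate the catalyst loads on the terminal vinyl group and closes onto the crotonate C=C to form the five-membered butenolide with loss of propene, under neutral conditions that leave the base-sensitive C2–H and its configuration untouched.

**Step 5**
Reactants: 8 syringaldehyde
Product: 9 4-(benzyloxy)-3,5-dimethoxybenzaldehyde
Conditions: BnBr, K2CO3, DMF, 60 °C
Reagents that add atoms: benzyl bromide, BrCc1ccccc1
Why: Williamson ether synthesis, with the polar solvent and gentle heating compensating for the two flanking methoxy groups.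

**Step 6**
Reactants: 9 4-(benzyloxy)-3,5-dimethoxybenzaldehyde
Product: 10 [4-(benzyloxy)-3,5-dimethoxyphenyl]methanol
Conditions: NaBH4, MeOH, 0 °C
Reagents that add atoms: none
Why: Borohydride reduction of an aromatic aldehyde, with no other reducible group present.

**Step 7**
Reactants: 10 [4-(benzyloxy)-3,5-dimethoxyphenyl]methanol
Product: 11 4-(benzyloxy)-3,5-dimethoxybenzyl bromide
Conditions: PBr3, Et2O, 0 °C; used freshly prepared without chromatography
Reagents that add atoms: phosphorus tribromide, BrP(Br)Br
Why: PBr3 activates the benzylic hydroxyl for SN2 displacement by bromide, a standard conversion that at 0 °C leaves the aryl benzyl ether intact.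

**Step 8**
Reactants: 7 (5R)-5-[4-(benzyloxy)-3-methoxyphenyl]furan-2(5H)-one; 11 4-(benzyloxy)-3,5-dimethoxybenzyl bromide
Product: 13 (3R,4R,5R)-3-[4-(benzyloxy)-3,5-dimethoxybenzyl]-5-[4-(benzyloxy)-3-methoxyphenyl]-4-methyldihydrofuran-2(3H)-one, via lithium enolate 12 (not isolated)
Conditions: MeLi (2.3 equiv), CuI (1.2 equiv), Et2O, 0 °C; 7, THF, −78 °C; then DMPU, 11 (2 equiv), −78 → −20 °C; aq. NH4Cl/NH3
Reagents that add atoms: lithium dimethylcuprate Me2CuLi, [Li+].C[Cu-]C (made in the flask from methyllithium, [Li]C, and CuI)
Why: Me2CuLi binds the C3=C4 π bond of the flat butenolide ring on the face away from the C2 aryl group, adds oxidatively at C3 to a transient trivalent-copper species and eliminates reductively to make C3–CH3, which leaves lithium enolate 12; 12 then attacks the benzylic bromide 11 in an SN2 reaction to make C4–C7'. The closest known reaction type is the tandem conjugate addition–enolate alkylation (three-component coupling) of butenolides familiar from lignan lactone synthesis. No ring closes, since the lactone ring of 7 is carried through unchanged and both new bonds are exocyclic. C3 is controlled by the resolved C2 centre (anti addition, 2,3-trans) and C4 by the new C3 methyl group, which shields one face of the planar enolate (3,4-trans), the arrangement that is also favoured thermodynamically at this epimerisable carbon. Conjugate addition has to outrun removal of the doubly activated C2–H, which would racemise 7 through its dienolate, and the soft, weakly basic cuprate at −78 °C with CuI kept in slight excess (no free MeLi) secures that. C-alkylation has to outrun proton exchange and a second alkylation, which the highly reactive electron-rich benzylic bromide used in excess, DMPU as cosolvent and the hindered tertiary C4–H of 13 secure.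

**Step 9**
Reactants: 13 (3R,4R,5R)-3-[4-(benzyloxy)-3,5-dimethoxybenzyl]-5-[4-(benzyloxy)-3-methoxyphenyl]-4-methyldihydrofuran-2(3H)-one
Product: 14 (1R,2R,3R)-1-[4-(benzyloxy)-3-methoxyphenyl]-3-[4-(benzyloxy)-3,5-dimethoxybenzyl]-2-methylbutane-1,4-diol
Conditions: LiAlH4, THF, 0 °C → rt; then H2O
Reagents that add atoms: none
Why: Hydride reduction of a lactone to the 1,4-diol touches none of the three stereocentres, because attack at the C5 carbonyl is far faster than enolisation at C4.

**Step 10**
Reactants: 14 (1R,2R,3R)-1-[4-(benzyloxy)-3-methoxyphenyl]-3-[4-(benzyloxy)-3,5-dimethoxybenzyl]-2-methylbutane-1,4-diol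
Product: 16 (2R,3R,4R)-2-[4-(benzyloxy)-3-methoxyphenyl]-4-[4-(benzyloxy)-3,5-dimethoxybenzyl]-3-methyltetrahydrofuran, via primary tosylate 15 (not isolated)
Conditions: TsCl (1.1 equiv), Et3N, DMAP (cat.), CH2Cl2, 0 °C; aq. wash, crude 15, NaH, THF, 0 °C → rt
Reagents that add atoms: p-toluenesulfonyl chloride, Cc1ccc(cc1)S(=O)(=O)Cl (its sulfonyl group is held by 15 and leaves again on ring closure)
Why: Selective sulfonylation of the primary C5–OH over the flanked secondary benzylic C2–OH is followed by an intramolecular Williamson etherification (5-exo-tet) in which the C2 alkoxide is the nucleophile, so the C2–O bond and its configuration are retained.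

**Step 11**
Reactants: 16 (2R,3R,4R)-2-[4-(benzyloxy)-3-methoxyphenyl]-4-[4-(benzyloxy)-3,5-dimethoxybenzyl]-3-methyltetrahydrofuran
Product: 17 (2R,3R,4R)-2-(4-hydroxy-3-methoxyphenyl)-4-(4-hydroxy-3,5-dimethoxybenzyl)-3-methyltetrahydrofuran (target, CID53359708)
Conditions: H2 (1 atm), 10% Pd/C, EtOAc, rt, stopped as soon as debenzylation is complete
Reagents that add atoms: none
Why: Catalytic hydrogenolysis should cleave the two aryl benzyl ethers, whose C–O bonds release phenols, much faster over Pd/C in a neutral aprotic solvent than the alkyl-type benzylic C2–O1 bond of the ring, and no stereocentre is involved.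

**Compound list**

1 | vanillin | COc1cc(C=O)ccc1O | starting material
2 | 4-(benzyloxy)-3-methoxybenzaldehyde | COc1cc(C=O)ccc1OCc1ccccc1 | intermediate
3 | vinylmagnesium bromide | C=C[Mg]Br | starting material
4 | (±)-1-[4-(benzyloxy)-3-methoxyphenyl]prop-2-en-1-ol (racemate) | COc1cc(C(O)C=C)ccc1OCc1ccccc1 | intermediate
5 | vinyl (E)-but-2-enoate (vinyl crotonate) | C=COC(=O)/C=C/C | starting material
6 | (1R)-1-[4-(benzyloxy)-3-methoxyphenyl]prop-2-en-1-yl (E)-but-2-enoate | COc1cc([C@@H](C=C)OC(=O)/C=C/C)ccc1OCc1ccccc1 | intermediate
7 | (5R)-5-[4-(benzyloxy)-3-methoxyphenyl]furan-2(5H)-one | COc1cc([C@@H]2OC(=O)C=C2)ccc1OCc1ccccc1 | intermediate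
8 | syringaldehyde | COc1cc(C=O)cc(OC)c1O | starting material
9 | 4-(benzyloxy)-3,5-dimethoxybenzaldehyde | COc1cc(C=O)cc(OC)c1OCc1ccccc1 | intermediate
10 | [4-(benzyloxy)-3,5-dimethoxyphenyl]methanol | COc1cc(CO)cc(OC)c1OCc1ccccc1 | intermediate
11 | 4-(benzyloxy)-3,5-dimethoxybenzyl bromide | COc1cc(CBr)cc(OC)c1OCc1ccccc1 | intermediate
12 | lithium (4R,5R)-5-[4-(benzyloxy)-3-methoxyphenyl]-4-methyl-4,5-dihydrofuran-2-olate (not isolated) | COc1cc([C@@H]2OC([O-])=C[C@H]2C)ccc1OCc1ccccc1.[Li+] | intermediate
13 | (3R,4R,5R)-3-[4-(benzyloxy)-3,5-dimethoxybenzyl]-5-[4-(benzyloxy)-3-methoxyphenyl]-4-methyldihydrofuran-2(3H)-one | COc1cc([C@@H]2OC(=O)[C@H](Cc3cc(OC)c(OCc4ccccc4)c(OC)c3)[C@H]2C)ccc1OCc1ccccc1 | intermediate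
14 | (1R,2R,3R)-1-[4-(benzyloxy)-3-methoxyphenyl]-3-[4-(benzyloxy)-3,5-dimethoxybenzyl]-2-methylbutane-1,4-diol | COc1cc([C@H](O)[C@H](C)[C@H](CO)Cc2cc(OC)c(OCc3ccccc3)c(OC)c2)ccc1OCc1ccccc1 | intermediate
15 | 4-O-(p-toluenesulfonyl) derivative of diol 14, (1R,2R,3R) (not isolated) | COc1cc([C@H](O)[C@H](C)[C@H](COS(=O)(=O)c2ccc(C)cc2)Cc2cc(OC)c(OCc3ccccc3)c(OC)c2)ccc1OCc1ccccc1 | intermediate
16 | (2R,3R,4R)-2-[4-(benzyloxy)-3-methoxyphenyl]-4-[4-(benzyloxy)-3,5-dimethoxybenzyl]-3-methyltetrahydrofuran | COc1cc([C@@H]2OC[C@H](Cc3cc(OC)c(OCc4ccccc4)c(OC)c3)[C@H]2C)ccc1OCc1ccccc1 | intermediate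
17 | (2R,3R,4R)-2-(4-hydroxy-3-methoxyphenyl)-4-(4-hydroxy-3,5-dimethoxybenzyl)-3-methyltetrahydrofuran | COc1cc([C@@H]2OC[C@H](Cc3cc(OC)c(O)c(OC)c3)[C@H]2C)ccc1O | target

**Step count**

Total steps: 11. Longest linear sequence: 8 (steps 1–4 and 8–11). The three-step bromide branch (steps 5–7) joins at step 8.

**Steps most likely to fail**

Step 8.
- What may go wrong: slow capture of the copper-containing enolate, proton exchange between enolate and product, consumption of the bromide by residual methylcopper species, or partial racemisation by deprotonation at C2.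
- The fallback sets out from 7 and comes back at 13. It keeps both disconnections but separates the two bond formations.
- Compound 7 is treated with Me2CuLi as before, the mixture is quenched with aq. NH4Cl, and (4R,5R)-5-[4-(benzyloxy)-3-methoxyphenyl]-4-methyldihydrofuran-2(3H)-one F1 is isolated.
- A copper-free enolate (again 12) is then generated from F1 with LiN(SiMe3)2 in THF at −78 °C and alkylated with 11. Attack anti to the methyl group should again lead to 13.

Step 3.
- What may go wrong: sluggish acyl transfer from the conjugated donor, or too little discrimination between the enantiomers with this acyl group.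
- The fallback sets out from 4 and comes back at 7. It separates the acyl group used for resolution from the one used for ring closure.
- Compound 4 is resolved with vinyl acetate and the same lipase to (1R)-1-[4-(benzyloxy)-3-methoxyphenyl]prop-2-en-1-yl acetate F2.
- K2CO3 in MeOH at 0 °C frees (1R)-1-[4-(benzyloxy)-3-methoxyphenyl]prop-2-en-1-ol F3.
- Acryloyl chloride with Et3N in CH2Cl2 at −20 °C gives (1R)-1-[4-(benzyloxy)-3-methoxyphenyl]prop-2-en-1-yl acrylate F4.
- F4 is closed under the conditions of step 4 to 7.

Step 11.
- What may go wrong: over-reduction by hydrogenolytic opening of the ring at the benzylic C2–O1 bond, which becomes more likely once the para phenol is free.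
- The fallback sets out from 16 and comes back at 17. It replaces hydrogenation by a benzyl-to-silyl exchange followed by fluoride.
- Et3SiH, Pd(OAc)2 (cat.) and Et3N in CH2Cl2 at rt, without hydrogen gas and with the amine moderating the catalyst, should give (2R,3R,4R)-2-[3-methoxy-4-(triethylsilyloxy)phenyl]-4-[3,5-dimethoxy-4-(triethylsilyloxy)benzyl]-3-methyltetrahydrofuran F5.
- Bu4NF buffered with AcOH in THF at 0 °C then frees both phenols to give 17.

**Further compounds**

F1 | step 8 | (4R,5R)-5-[4-(benzyloxy)-3-methoxyphenyl]-4-methyldihydrofuran-2(3H)-one | COc1cc([C@@H]2OC(=O)C[C@H]2C)ccc1OCc1ccccc1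
F2 | step 3 | (1R)-1-[4-(benzyloxy)-3-methoxyphenyl]prop-2-en-1-yl acetate | COc1cc([C@@H](C=C)OC(C)=O)ccc1OCc1ccccc1
F3 | step 3 | (1R)-1-[4-(benzyloxy)-3-methoxyphenyl]prop-2-en-1-ol | COc1cc([C@@H](C=C)O)ccc1OCc1ccccc1
F4 | step 3 | (1R)-1-[4-(benzyloxy)-3-methoxyphenyl]prop-2-en-1-yl acrylate | COc1cc([C@@H](C=C)OC(=O)C=C)ccc1OCc1ccccc1
F5 | step 11 | (2R,3R,4R)-2-[3-methoxy-4-(triethylsilyloxy)phenyl]-4-[3,5-dimethoxy-4-(triethylsilyloxy)benzyl]-3-methyltetrahydrofuran | COc1cc([C@@H]2OC[C@H](Cc3cc(OC)c(O[Si](CC)(CC)CC)c(OC)c3)[C@H]2C)ccc1O[Si](CC)(CC)CC
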